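**Retrosynthetic overview**
1. Numbering: C1 methacrylate carbinol, C2 CH2, C3 isobutyrate carbinol, C4 quaternary C(CH3), C5 CH next to ketone C6, C7=C8(CH3) alkene, C9 and C10 the other cyclobutane CH, C11 CMe2. Rings: cyclobutane C4–C5–C10–C9, cyclohexenone C4–C5–C6–C7–C8–C9, cycloheptane C1–C2–C3–C4–C5–C10–C11.
2. Feature: the single carbon C10 bridges C5 and C9, the two ring neighbours of quaternary C4. With the carbonyl shifted from C6 to C7, these become the two β-carbons of a 2,4-dimethyl-4-alkylcyclohexa-2,5-dienone. Cutting C5–C10 and C9–C10 together therefore removes the cycloheptane and the cyclobutane and leaves monocycle 20, with C10 as a CHI2 group.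
3. After the cascade: 1,3-carbonyl transposition of ketone 22 (C7=C8 enol triflate, reduction, allylic oxidation at C6), then exchange of TBS for methacrylate at O1.
4. Before the cascade: CHI2 from a C10 aldehyde masked as a vinyl group; the dienone by two dehydrogenations of a regiodefined silyl enol ether; the O3 isobutyrate and C1 by an Evans–Tishchenko reaction; C2–C3 by a boron aldol; C4 and the six-membered ring by an enantioselective Diels–Alder reaction.
5. Ring order: six-membered ring (step 2), then the seven- and four-membered rings in one operation (step 11).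

Key step: step 11

Assumption: the hands of the two chiral reagents (the (S)-oxazaborolidine of step 2 and (−)-Ipc2BCl of step 4) are assigned from the accepted transition-state models for α-substituted enals and for methyl ketone boron enolates. Both antipodes are commercial, so a reversed sense would be met by exchanging the reagent enantiomer only.
Abbreviations: TIPS triisopropylsilyl, TBS tert-butyldimethylsilyl, Ipc isopinocampheyl, Tf trifluoromethanesulfonyl.

**Step 1**
Reactants: 1 3-methylbut-3-en-2-one
Product: 2 3-methyl-2-(triisopropylsilyloxy)buta-1,3-diene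
Conditions: TIPSOTf, Et3N, Et2O, 0 °C
Reagents that add atoms: triisopropylsilyl triflate, CC(C)[Si](C(C)C)(C(C)C)OS(=O)(=O)C(F)(F)F
Why: Soft enolisation and O-silylation at the only enolisable position (the acetyl CH3) should give the 2-silyloxydiene, and the bulky TIPS group is chosen because this enol ether has to survive steps 2 to 6.

**Step 2**
Reactants: 2 3-methyl-2-(triisopropylsilyloxy)buta-1,3-diene; 3 methacrolein
Product: 4 (S)-1,3-dimethyl-4-(triisopropylsilyloxy)cyclohex-3-ene-1-carbaldehyde
Conditions: (S)-3,3-diphenyl-1-(2-methylphenyl)tetrahydro-1H,3H-pyrrolo[1,2-c][1,3,2]oxazaborole (20 mol %), HN(SO2CF3)2 (18 mol %), CH2Cl2, −78 °C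
Reagents that add atoms: none
Why: Enantioselective Diels–Alder reaction under cationic oxazaborolidine catalysis: the siloxy group directs the para regiochemistry (its CH2 terminus bonds to the enal β-carbon, so the ring methyl ends on C8), and the catalyst, which binds s-trans methacrolein through boron and a formyl C–H···O contact and covers one face with a phenyl group, sets quaternary C4 as (S), the arrangement that is called (R) in 28 only because ligand priorities change.

**Step 3**
Reactants: 5 2,2-dimethylbut-3-enoic acid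
Product: 7 3,3-dimethylpent-4-en-2-one, via dilithium diolate 6 (not isolated)
Conditions: MeLi (2.1 equiv), Et2O, 0 °C; then poured into cold aq. HCl
Reagents that add atoms: methyllithium, [Li]C
Why: Addition of an organolithium to a lithium carboxylate stops at the gem-diolate and releases the methyl ketone only on quenching, and the vinyl group is carried as the masked C10 aldehyde because an ester at C10 could not be reduced later beside the isobutyrate and the ring carbonyl.

**Step 4**
Reactants: 7 3,3-dimethylpent-4-en-2-one; 4 (S)-1,3-dimethyl-4-(triisopropylsilyloxy)cyclohex-3-ene-1-carbaldehyde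
Product: 10 (1R)-1-[(1S)-1,3-dimethyl-4-(triisopropylsilyloxy)cyclohex-3-en-1-yl]-1-hydroxy-4,4-dimethylhex-5-en-3-one, via boron enolate 8 (not isolated), via boron aldolate 9 (not isolated)
Conditions: (−)-Ipc2BCl, Et3N, Et2O, 0 °C; then 4, −78 → −20 °C; then MeOH, pH 7 buffer, 30 % H2O2, 0 °C
Reagents that add atoms: none
Why: Reagent-controlled boron aldol reaction of a methyl ketone: the aldehyde carries two nearly equal ring CH2 arms on C4 and offers no useful Felkin bias, so the isopinocampheyl ligands choose the aldehyde face and should set C3 as (R), the minor C3 epimer being removable by chromatography because 4 is a single enantiomer.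

**Step 5**
Reactants: 10 β-hydroxy ketone of step 4; 11 isobutyraldehyde
Product: 12 (1R,3R)-1-[(1S)-1,3-dimethyl-4-(triisopropylsilyloxy)cyclohex-3-en-1-yl]-3-hydroxy-4,4-dimethylhex-5-en-1-yl 2-methylpropanoate
Conditions: 11 (6 equiv), SmI2 (0.3 equiv), THF, −10 °C, dark
Reagents that add atoms: none
Why: Evans–Tishchenko reaction: the hemiacetal of O3 with isobutyraldehyde, held on a trivalent samarium alkoxide together with the C1 ketone, hands over its hydride through a chair-like bicyclic transition state, which should give the 1,3-anti alcohol (C1 R) and place the isobutyrate on O3 in the same operation.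

**Step 6**
Reactants: 12 hydroxy isobutyrate of step 5
Product: 13 (1R,3R)-3-(tert-butyldimethylsilyloxy)-1-[(1S)-1,3-dimethyl-4-(triisopropylsilyloxy)cyclohex-3-en-1-yl]-4,4-dimethylhex-5-en-1-yl 2-methylpropanoate
Conditions: TBSOTf, 2,6-lutidine, CH2Cl2, −78 → 0 °C
Reagents that add atoms: tert-butyldimethylsilyl triflate, CC(C)(C)[Si](C)(C)OS(=O)(=O)C(F)(F)F
Why: Silylation with a silyl triflate and a non-nucleophilic base reaches the neopentylic C1 alcohol at low temperature, where 1,3-acyl migration from O3 does not compete, and gives a group that is no radical acceptor (a methacrylate placed now would be one).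

**Step 7**
Reactants: 13 bis-silyl compound of step 6
Product: 14 (1R,3R)-3-(tert-butyldimethylsilyloxy)-1-[(1S)-1,3-dimethyl-4-oxocyclohex-2-en-1-yl]-4,4-dimethylhex-5-en-1-yl 2-methylpropanoate
Conditions: Pd(OAc)2 (1.1 equiv), MeCN–CH2Cl2, 40 °C
Reagents that add atoms: none
Why: Saegusa–Ito oxidation: divalent palladium takes the enol ether at C8 and β-hydride elimination of a C9 hydrogen should give the C8=C9 enone, whose position is fixed by the regiodefined enol ether from step 2, while the vinyl group has no allylic hydrogen to lose.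

**Step 8**
Reactants: 14 enone of step 7
Product: 16 (1R,3R)-3-(tert-butyldimethylsilyloxy)-1-[(1S)-1,3-dimethyl-4-oxocyclohexa-2,5-dien-1-yl]-4,4-dimethylhex-5-en-1-yl 2-methylpropanoate, via trimethylsilyl dienol ether 15 (not isolated)
Conditions: Me3SiOTf, Et3N, CH2Cl2, 0 °C; crude, then Pd(OAc)2 (1.1 equiv), MeCN, 23 °C
Reagents that add atoms: none
Why: Because C4 is quaternary the enone can be enolised only at C6, so soft silylation gives one cross-conjugated dienol ether and a second Saegusa–Ito oxidation should give the dienone, which is safe from retro-aldol aromatisation because O3 is already acylated.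

**Step 9**
Reactants: 16 vinyl dienone of step 8
Product: 18 (1R,3R)-3-(tert-butyldimethylsilyloxy)-1-[(1S)-1,3-dimethyl-4-oxocyclohexa-2,5-dien-1-yl]-4,4-dimethyl-5-oxopentyl 2-methylpropanoate, via terminal diol 17 (not isolated)
Conditions: OsO4 (2 mol %), NaIO4, 2,6-lutidine, dioxane–H2O, 23 °C
Reagents that add atoms: OsO4 (oxygen carrier), O=[Os](=O)(=O)=O; NaIO4 (terminal oxidant), [Na+].[O-]I(=O)(=O)=O
Why: Lemieux–Johnson cleavage: electrophilic OsO4 should take the isolated monosubstituted alkene ahead of the two electron-poor dienone alkenes that flank quaternary C4, and periodate cleaves the diol to a non-enolisable aldehyde.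

**Step 10**
Reactants: 18 dienone aldehyde of step 9
Product: 20 (1R,3R)-3-(tert-butyldimethylsilyloxy)-1-[(1S)-1,3-dimethyl-4-oxocyclohexa-2,5-dien-1-yl]-5,5-diiodo-4,4-dimethylpentyl 2-methylpropanoate, via N-silylhydrazone 19 (not isolated)
Conditions: TBSNHNHTBS (1.05 equiv), Sc(OTf)3 (1 mol %), CH2Cl2, 0 → 23 °C; evaporate; then added to I2, Et3N, THF, 0 °C, dark
Reagents that add atoms: iodine, II
Why: Hydrazone–iodine oxidation in its N-silylhydrazone form (the gem-diiodide counterpart of the Barton vinyl iodide synthesis): the bulky, weakly nucleophilic bis-silylhydrazine should condense with the aldehyde far faster than with the cross-conjugated ketone and neither adds in conjugate fashion nor cleaves the ester as free hydrazine could, and since C11 is quaternary the diazo intermediate can end only as the gem-diiodide and not as a vinyl iodide.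

**Step 11**
Reactants: 20 gem-diiodide dienone of step 10
Product: 22 1-O-TBS-3-O-isobutyryl-longipinan-7-one (route numbering; C8 methyl syn to the C4 methyl), via bicyclic iodide 21 (not isolated)
Conditions: (Me3Si)3SiH (2.4 equiv, syringe pump, 12 h), Et3B (5 × 0.1 equiv), air bleed, benzene, 3 mM, 25 °C, dark
Reagents that add atoms: none
Why: Proposed new method: Et• from Et3B and O2 starts a silyl-radical chain in which (Me3Si)3Si• abstracts one iodine from C10, the α-iodoalkyl radical adds to the unsubstituted β-carbon C5 (7-exo-trig, closing the cycloheptane C1–C2–C3–C4–C5–C10–C11), the electrophilic C6 radical takes hydrogen from the silane to give iodide 21, and abstraction of the second iodine gives a secondary C10 radical that adds to C9 (4-exo-trig, closing the cyclobutane C4–C5–C10–C9) before the tertiary C8 radical is quenched by the silane. The closest known reaction types are reductive radical conjugate cyclisations onto 4,4-disubstituted cyclohexadienones, 4-exo-trig closures onto unsaturated carbonyl acceptors assisted by gem-dialkyl groups, and gem-dihalides spent as two successive radicals, but their union on one carbon in one flask has not been shown. C5, C9 and C10 are dictated by C4 alone, because the C3–C11 chain reaches only the dienone face on which it stands and a one-carbon bridge across C5 and C9 can only be cis, which also forces C11 on C10 to point toward C4. C8 is set by hydrogen transfer to the face syn to C10–H, away from the C4 methyl group, and is erased in step 12, so its configuration does not matter. No site selectivity is needed, since first attack at C9 and second attack at C5 gives the same 22; what is needed is that each closure beats hydrogen transfer to the C10 radical, which the 3 mM dilution, the slow silane addition and the Thorpe–Ingold compression by quaternary C4 and C11 are meant to secure. The weak point is that the strained 4-exo adduct radical can reopen at C9–C10 or at C4–C9, so the polarity-matched hydrogen transfer from the hydridic silane to this electrophilic α-keto radical (or its capture at oxygen by Et3B as an enol borinate, which gives the same ketone on work-up) has to be faster than ring opening.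

**Step 12**
Reactants: 22 tricyclic C7 ketone of step 11
Product: 23 C7=C8 trimethylsilyl enol ether of 22
Conditions: Me3SiCl, NaI, Et3N, MeCN, 23 → 40 °C
Reagents that add atoms: chlorotrimethylsilane, C[Si](C)(C)Cl
Why: Enol silylation with Me3SiI made in the flask under amine buffering runs under equilibrating conditions and should favour the tetrasubstituted C7=C8 enol ether over the C6=C7 isomer, as with 2-methylcyclohexanone, which is needed because kinetic deprotonation would go to C6.

**Step 13**
Reactants: 23 silyl enol ether of step 12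
Product: 24 C7=C8 enol triflate
Conditions: CsF, PhNTf2, 1,2-dimethoxyethane, 23 °C
Reagents that add atoms: N-phenylbis(trifluoromethanesulfonimide), O=S(=O)(N(c1ccccc1)S(=O)(=O)C(F)(F)F)C(F)(F)F
Why: Fluoride releases the regiodefined enolate in the presence of the triflating agent, so that it is sulfonylated before it can equilibrate and without an organolithium or strong amide base that would attack the isobutyrate.

**Step 14**
Reactants: 24 enol triflate of step 13
Product: 25 1-O-TBS-3-O-isobutyryl-longipin-7-ene (C7=C8 alkene, methyl on C8)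
Conditions: Pd(OAc)2 (5 mol %), PPh3 (10 mol %), HCO2H, Et3N, DMF, 60 °C
Reagents that add atoms: none
Why: Palladium-catalysed formate reduction of an enol triflate (oxidative addition to zerovalent palladium, formate exchange, loss of CO2, reductive elimination) replaces OTf by H without moving the alkene and leaves ester and silyl ether alone.

**Step 15**
Reactants: 25 alkene of step 14
Product: 26 1-O-TBS-3-O-isobutyryl-longipin-7-en-6-one
Conditions: CrO3, 3,5-dimethylpyrazole, CH2Cl2, −20 °C
Reagents that add atoms: chromium trioxide, O=[Cr](=O)=O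
Why: Allylic oxidation with the CrO3–dimethylpyrazole complex follows the α-pinene to verbenone pattern, since C6 is the only allylic methylene, C9–H is a bridgehead hydrogen whose allylic intermediate cannot become planar, and the C8 methyl group is the less reactive site with this reagent.

**Step 16**
Reactants: 26 silyl enone of step 15
Product: 27 1-hydroxy-3-O-isobutyryl-longipin-7-en-6-one
Conditions: HF·pyridine, THF, 0 → 23 °C
Reagents that add atoms: none
Why: Acidic fluoride desilylation removes the hindered TBS ether while avoiding the basic conditions under which the isobutyrate could migrate from O3 to O1.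

**Step 17**
Reactants: 27 alcohol of step 16
Product: 28 CNP0214356.1
Conditions: methacryloyl chloride, Et3N, 4-dimethylaminopyridine, CH2Cl2, 0 → 23 °C
Reagents that add atoms: methacryloyl chloride, C=C(C)C(=O)Cl
Why: Acyl-pyridinium catalysed esterification reaches the neopentylic secondary alcohol with retention at C1 and touches no other group.

**Compound list**
1 | 3-methylbut-3-en-2-one | CC(=O)C(C)=C | starting material
2 | 3-methyl-2-(triisopropylsilyloxy)buta-1,3-diene | C=C(C)C(=C)O[Si](C(C)C)(C(C)C)C(C)C | intermediate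
3 | methacrolein | C=C(C)C=O | starting material
4 | (S)-1,3-dimethyl-4-(triisopropylsilyloxy)cyclohex-3-ene-1-carbaldehyde | O=C[C@@]1(C)CCC(O[Si](C(C)C)(C(C)C)C(C)C)=C(C)C1 | intermediate
5 | 2,2-dimethylbut-3-enoic acid | C=CC(C)(C)C(=O)O | starting material
6 | dilithium 3,3-dimethylpent-4-ene-2,2-diolate (not isolated) | C=CC(C)(C)C(C)([O-])[O-].[Li+].[Li+] | intermediate
7 | 3,3-dimethylpent-4-en-2-one | C=CC(C)(C)C(C)=O | intermediate
8 | diisopinocampheylboron enolate of 7 (not isolated) | C=CC(C)(C)C(=C)OB([C@@H]1C[C@@H]2C[C@H]([C@H]1C)C2(C)C)[C@@H]1C[C@@H]2C[C@H]([C@H]1C)C2(C)C | intermediate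
9 | O3-diisopinocampheylboron aldolate of 10 (not isolated) | C=CC(C)(C)C(=O)C[C@@H](OB([C@@H]1C[C@@H]2C[C@H]([C@H]1C)C2(C)C)[C@@H]1C[C@@H]2C[C@H]([C@H]1C)C2(C)C)[C@@]1(C)CCC(O[Si](C(C)C)(C(C)C)C(C)C)=C(C)C1 | intermediate
10 | (1R)-1-[(1S)-1,3-dimethyl-4-(triisopropylsilyloxy)cyclohex-3-en-1-yl]-1-hydroxy-4,4-dimethylhex-5-en-3-one | C=CC(C)(C)C(=O)C[C@@H](O)[C@@]1(C)CCC(O[Si](C(C)C)(C(C)C)C(C)C)=C(C)C1 | intermediate
11 | isobutyraldehyde | CC(C)C=O | starting material
12 | (1R,3R)-1-[(1S)-1,3-dimethyl-4-(triisopropylsilyloxy)cyclohex-3-en-1-yl]-3-hydroxy-4,4-dimethylhex-5-en-1-yl 2-methylpropanoate | C=CC(C)(C)[C@H](O)C[C@@H](OC(=O)C(C)C)[C@@]1(C)CCC(O[Si](C(C)C)(C(C)C)C(C)C)=C(C)C1 | intermediate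
13 | O1-TBS ether of 12 | C=CC(C)(C)[C@H](O[Si](C)(C)C(C)(C)C)C[C@@H](OC(=O)C(C)C)[C@@]1(C)CCC(O[Si](C(C)C)(C(C)C)C(C)C)=C(C)C1 | intermediate
14 | (1R,3R)-3-(tert-butyldimethylsilyloxy)-1-[(1S)-1,3-dimethyl-4-oxocyclohex-2-en-1-yl]-4,4-dimethylhex-5-en-1-yl 2-methylpropanoate | C=CC(C)(C)[C@H](O[Si](C)(C)C(C)(C)C)C[C@@H](OC(=O)C(C)C)[C@@]1(C)CCC(=O)C(C)=C1 | intermediate
15 | 4-(trimethylsilyloxy)cyclohexa-2,4-dienyl analogue of 14 (not isolated) | C=CC(C)(C)[C@H](O[Si](C)(C)C(C)(C)C)C[C@@H](OC(=O)C(C)C)[C@@]1(C)CC=C(O[Si](C)(C)C)C(C)=C1 | intermediate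
16 | (1R,3R)-3-(tert-butyldimethylsilyloxy)-1-[(1S)-1,3-dimethyl-4-oxocyclohexa-2,5-dien-1-yl]-4,4-dimethylhex-5-en-1-yl 2-methylpropanoate | C=CC(C)(C)[C@H](O[Si](C)(C)C(C)(C)C)C[C@@H](OC(=O)C(C)C)[C@@]1(C)C=CC(=O)C(C)=C1 | intermediate
17 | 5,6-diol from 16, C10 epimers (not isolated) | OCC(O)C(C)(C)[C@H](O[Si](C)(C)C(C)(C)C)C[C@@H](OC(=O)C(C)C)[C@@]1(C)C=CC(=O)C(C)=C1 | intermediate
18 | (1R,3R)-3-(tert-butyldimethylsilyloxy)-1-[(1S)-1,3-dimethyl-4-oxocyclohexa-2,5-dien-1-yl]-4,4-dimethyl-5-oxopentyl 2-methylpropanoate | O=CC(C)(C)[C@H](O[Si](C)(C)C(C)(C)C)C[C@@H](OC(=O)C(C)C)[C@@]1(C)C=CC(=O)C(C)=C1 | intermediate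
19 | (E)-N-TBS hydrazone of 18 (not isolated) | CC(C)(C)[Si](C)(C)N/N=C/C(C)(C)[C@H](O[Si](C)(C)C(C)(C)C)C[C@@H](OC(=O)C(C)C)[C@@]1(C)C=CC(=O)C(C)=C1 | intermediate
20 | (1R,3R)-3-(tert-butyldimethylsilyloxy)-1-[(1S)-1,3-dimethyl-4-oxocyclohexa-2,5-dien-1-yl]-5,5-diiodo-4,4-dimethylpentyl 2-methylpropanoate | IC(I)C(C)(C)[C@H](O[Si](C)(C)C(C)(C)C)C[C@@H](OC(=O)C(C)C)[C@@]1(C)C=CC(=O)C(C)=C1 | intermediate
21 | cis-fused bicyclic C10 iodide with C5–C10 closed and the C8=C9 enone intact, C10 epimers (not isolated) | CC(C)(C)[Si](C)(C)O[C@@H]1C[C@@H](OC(=O)C(C)C)[C@]2(C)C=C(C)C(=O)C[C@@H]2C(I)C1(C)C | intermediate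
22 | 1-O-TBS-3-O-isobutyryl-longipinan-7-one, C1, C3, C4, C5, C9, C10 as in 28, C8 methyl syn to the C4 methyl | CC(C)(C)[Si](C)(C)O[C@@H]1C[C@@H](OC(=O)C(C)C)[C@@]2(C)[C@@H]3CC(=O)[C@H](C)[C@H]2[C@@H]3C1(C)C | intermediate
23 | C7=C8 trimethylsilyl enol ether of 22 | CC(C)(C)[Si](C)(C)O[C@@H]1C[C@@H](OC(=O)C(C)C)[C@@]2(C)[C@@H]3CC(O[Si](C)(C)C)=C(C)[C@H]2[C@@H]3C1(C)C | intermediate
24 | C7=C8 enol triflate | CC(C)(C)[Si](C)(C)O[C@@H]1C[C@@H](OC(=O)C(C)C)[C@@]2(C)[C@@H]3CC(OS(=O)(=O)C(F)(F)F)=C(C)[C@H]2[C@@H]3C1(C)C | intermediate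
25 | 1-O-TBS-3-O-isobutyryl-longipin-7-ene | CC(C)(C)[Si](C)(C)O[C@@H]1C[C@@H](OC(=O)C(C)C)[C@@]2(C)[C@@H]3CC=C(C)[C@H]2[C@@H]3C1(C)C | intermediate
26 | 1-O-TBS-3-O-isobutyryl-longipin-7-en-6-one | CC(C)(C)[Si](C)(C)O[C@@H]1C[C@@H](OC(=O)C(C)C)[C@@]2(C)[C@@H]3C(=O)C=C(C)[C@H]2[C@@H]3C1(C)C | intermediate
27 | 1-hydroxy-3-O-isobutyryl-longipin-7-en-6-one | O[C@@H]1C[C@@H](OC(=O)C(C)C)[C@@]2(C)[C@@H]3C(=O)C=C(C)[C@H]2[C@@H]3C1(C)C | intermediate
28 | CNP0214356.1, (1R,3R,4R,5R,9R,10S)-3-isobutyryloxy-1-methacryloyloxy-longipin-7-en-6-one (route numbering) | C=C(C)C(=O)O[C@@H]1C[C@@H](OC(=O)C(C)C)[C@@]2(C)[C@@H]3C(=O)C=C(C)[C@H]2[C@@H]3C1(C)C | target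

**Total step count:** 17. **Longest linear sequence:** 16 (steps 1, 2 and 4 to 17, from 3-methylbut-3-en-2-one).

**Steps most likely to fail**

1. Step 11.
   - What may go wrong: hydrogen transfer to either C10 radical ahead of ring closure; a 1,5-hydrogen shift from C3–H to the first C10 radical; and above all reopening of the cyclobutane (scission of C9–C10 or of C4–C9) before the C8 radical is quenched.
   - Fallback: known reaction types only. It sets out from aldehyde 18, so step 10 is skipped as well, and comes back at 22.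
   - Aldehyde 18 is treated with SmI2 (2.2 equiv) and t-BuOH in THF at −78 °C. This ketyl–olefin reductive cyclisation (7-exo-trig onto C5) should give the bicyclic hydroxy enone F1.
   - Dess–Martin periodinane oxidises the C10 carbinol to the bicyclic enedione F2.
   - A second exposure to SmI2 in THF–MeOH closes C9–C10 by the established 4-exo-trig ketyl–olefin cyclisation to the tricyclic cyclobutanol F3. Here the adduct radical is reduced at once by divalent samarium to the enolate, so the closure cannot revert.
   - The tertiary alcohol is acylated with methyl chlorooxoacetate and 4-dimethylaminopyridine to the methyl oxalate F4.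
   - Bu3SnH with 2,2′-azobis(isobutyronitrile) in refluxing toluene (Barton–McCombie deoxygenation in its oxalate form) puts hydrogen on the only open face of C10 to give 22.

2. Step 4.
   - What may go wrong: poor facial selectivity, because methyl ketone diisopinocampheylboron enolates discriminate only moderately and the aldehyde adds no bias of its own; also sluggish addition to the neopentylic aldehyde.
   - Fallback: an auxiliary-based acetate aldol followed by ketone construction. It sets out from 4 and comes back at 10.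
   - (R)-2-hydroxy-1,2,2-triphenylethyl acetate is doubly deprotonated with LDA in THF and combined with 4 at −100 °C. These purely basic conditions leave the TIPS enol ether alone and should give the β-hydroxy ester F5, which can be brought to one diastereomer by crystallisation.
   - MeNH(OMe)·HCl with i-PrMgCl converts it into the Weinreb amide F6.
   - 3-Methylbut-2-enylmagnesium chloride (3 equiv) then adds through its γ-carbon (SE2′) to install C11 with its two methyl groups and the vinyl group, giving 10.

3. Step 12.
   - What may go wrong: enolisation toward C6 instead of C8, which would carry the wrong alkene position through steps 13 to 15.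
   - Fallback: it uses the natural kinetic preference for C6 and replaces the allylic oxidation. It sets out from 22 and comes back at 26.
   - LiHMDS in THF at −78 °C followed by 2-(phenylsulfonyl)-3-phenyloxaziridine should give the C6 α-hydroxy ketone F7.
   - Dess–Martin periodinane gives the 1,2-dione. It can enolise only toward C8, because C5 is a bridgehead, and so rests as the diosphenol F8, which already holds the C6 ketone and the C7=C8 alkene.
   - Tf2O and pyridine give the α-triflyloxy enone F9.
   - Pd(OAc)2, PPh3, HCO2H and Et3N in DMF remove the triflate to give 26.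

**Further compounds**
F1 | step 11 | bicyclic C10 hydroxy enone with C5–C10 closed, C10 epimers | CC(C)(C)[Si](C)(C)O[C@@H]1C[C@@H](OC(=O)C(C)C)[C@]2(C)C=C(C)C(=O)C[C@@H]2C(O)C1(C)C
F2 | step 11 | bicyclic C7,C10 enedione | CC(C)(C)[Si](C)(C)O[C@@H]1C[C@@H](OC(=O)C(C)C)[C@]2(C)C=C(C)C(=O)C[C@@H]2C(=O)C1(C)C
F3 | step 11 | 10-hydroxy derivative of 22 (tertiary cyclobutanol) | CC(C)(C)[Si](C)(C)O[C@@H]1C[C@@H](OC(=O)C(C)C)[C@@]2(C)[C@@H]3CC(=O)[C@H](C)[C@H]2[C@]3(O)C1(C)C
F4 | step 11 | C10 methyl oxalate of F3 | CC(C)(C)[Si](C)(C)O[C@@H]1C[C@@H](OC(=O)C(C)C)[C@@]2(C)[C@@H]3CC(=O)[C@H](C)[C@H]2[C@]3(OC(=O)C(=O)OC)C1(C)C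
F5 | step 4 | (R)-2-hydroxy-1,2,2-triphenylethyl (3R)-3-[(1S)-1,3-dimethyl-4-(triisopropylsilyloxy)cyclohex-3-en-1-yl]-3-hydroxypropanoate | OC(c1ccccc1)(c1ccccc1)[C@@H](c1ccccc1)OC(=O)C[C@@H](O)[C@@]1(C)CCC(O[Si](C(C)C)(C(C)C)C(C)C)=C(C)C1
F6 | step 4 | (3R)-3-[(1S)-1,3-dimethyl-4-(triisopropylsilyloxy)cyclohex-3-en-1-yl]-3-hydroxy-N-methoxy-N-methylpropanamide | CON(C)C(=O)C[C@@H](O)[C@@]1(C)CCC(O[Si](C(C)C)(C(C)C)C(C)C)=C(C)C1
F7 | step 12 | 6-hydroxy derivative of 22 (OH on the face syn to C10–H) | CC(C)(C)[Si](C)(C)O[C@@H]1C[C@@H](OC(=O)C(C)C)[C@@]2(C)[C@@H]3[C@@H](O)C(=O)[C@H](C)[C@H]2[C@@H]3C1(C)C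
F8 | step 12 | diosphenol, 7-hydroxy derivative of 26 | CC(C)(C)[Si](C)(C)O[C@@H]1C[C@@H](OC(=O)C(C)C)[C@@]2(C)[C@@H]3C(=O)C(O)=C(C)[C@H]2[C@@H]3C1(C)C
F9 | step 12 | 7-triflyloxy derivative of 26 | CC(C)(C)[Si](C)(C)O[C@@H]1C[C@@H](OC(=O)C(C)C)[C@@]2(C)[C@@H]3C(=O)C(OS(=O)(=O)C(F)(F)F)=C(C)[C@H]2[C@@H]3C1(C)C
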